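## Structural features

The target is a single oxolane ring (O1, C2–C5) that carries the same 4-hydroxy-3-methoxyphenyl group on C2 and on C5, a methyl group and a tertiary hydroxyl on C3, and a methyl group on C4. All four ring carbons are contiguous stereocentres, (2R,3S,4S,5R): the two aryl groups are cis to each other, the two methyl groups are trans, the C3 hydroxyl is trans to the C2 aryl and cis to the C4 methyl, and the C5 aryl is trans to the C4 methyl. Without the C3 hydroxyl the molecule would be symmetric in connectivity, so this hydroxyl is what makes the two benzylic positions constitutionally different: C2 stands beside the carbinol, C5 beside a plain methine. The fragile points are the two ring C–O bonds, both benzylic to electron-rich arenes (acid ionisation, hydrogenolysis), the free phenols (oxidation to quinone methides) and the tertiary alcohol (elimination). The real difficulty is C3, a fully substituted carbinol carbon between C2 and C4, whose C–O bond must be fixed relative to both neighbours; addition to a C3 ketone would ask a nucleophile to choose between two similarly hindered faces. C5 is the easy centre, because a p-oxygenated benzylic ether carbon can be formed last through a stabilised cation and need not be carried through the route. The key step uses the fact that the C3 oxygen, C3, C4 and the aryl-bearing C5 are the O1–C5–C4–C3 array of a 3-aryl-4,5-dihydroisoxazole, so an aryl nitrile oxide adding across an E-configured C3=C4 alkene makes C3–O and C4–C5 at once, with C2 as the controlling centre.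

## Logic of the disconnections

**18 to 17.** The two phenolic O–CH2Ph bonds are cut (that is, the phenols are masked). Free phenols would let both benzylic positions ionise or oxidise through quinone methides in every acidic or oxidative step. The gain is that the arenes become inert spectators. The demand is that the final hydrogenolysis must remove two aryl benzyl ethers without touching the two benzylic C–O bonds of the ring.

**17 to 16.** The O1–C5 bond is cut. C5 is the benzylic carbon with no oxygenated neighbour, so its cation is the best stabilised one in the molecule, and capture by the C2 oxygen places the C5 aryl trans to the C4 methyl whatever the C5 configuration of 16. The gain is an open chain in which only three stereocentres have to be controlled. The demand is that ionisation occurs at C5 and not at C2.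

**16 to 15 to 14.** The O–Si bond at the C2 oxygen and the C5–H bond are removed in turn (protecting group and oxidation level). This exposes 14, in which the C3 hydroxyl and a C5 carbonyl stand in a 1,3-relation. The gain is a recognisable retron. The demand is that the ketone is reduced before fluoride is used, so that no β-hydroxy ketone meets a base, and that no selectivity at C5 is needed.

**14 to 12 (through 13).** The C5 carbonyl is replaced by C=N and the N–O bond is re-formed. The tertiary alcohol and the ketone then come masked in one five-membered heterocycle. The gain is that the hindered C3–O bond is no longer made by a nucleophile adding to a ketone. The demand is a reductive N–O cleavage that spares benzyl ethers, the silyl ether and the C4 centre.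

**12 to 7 and 11.** The C4–C5 and C3–O bonds are cut. This is the strategic cut: it halves the molecule into two pieces that each hold one arene, and it removes two stereocentres and the only ring of 12. The demand is regioselectivity (oxygen to C3), suprafacial addition to an E alkene, facial control by C2, and enough reactivity from a trisubstituted alkene.

**11 to 10 to 9 to 8.** The C≡N–O unit is traced back through loss of HCl and of chlorine to an oxime and then to the C=O of 8. 11 cannot be stored, so it is generated in the flask. The gain is a purchasable aldehyde as the source of one half. The demand is that chlorination stays on the oxime carbon and that 11 is released slowly.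

**7 to 6 to 5.** The O–Si bond is cut and the single enantiomer is traced to the racemate. The ether (not the free alcohol) is wanted in the key step because it cannot deliver the dipole by hydrogen bonding and it takes the inside position. The gain is that C2 is set by a kinetic resolution with a reliable sense, not by reduction of a ketone flanked by two sp2 groups. The demand is a resolution tolerant of an electron-rich benzylic allylic alcohol.

**5 to 4 and 3, then 4 to 2 to 1.** The C2–aryl bond is cut, then C–Mg and the phenolic O–benzyl bond. 3 brings the E alkene with both methyl groups ready-made. The gain is three cheap starting materials (1, 3, 8). The demand is clean 1,2-addition to an enal without loss of alkene geometry.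

## Other disconnections considered

**Alternative 1:** The cut removes both C–aryl bonds (C2–aryl and C5–aryl) and leaves an aryl-free chiral core, (3S,4R)-3-(acetyloxy)-3,4-dimethyloxolane-2,5-diyl diacetate A2.
- **Forward key step:** BF3·OEt2 would ionise the two anomeric acetates of A2 one after the other, and two equivalents of [4-(benzyloxy)-3-methoxyphenyl]zinc bromide A3 (reachable from 2) would add to the oxocarbenium ions. The product is (2R,3S,4S,5R)-2,5-bis[4-(benzyloxy)-3-methoxyphenyl]-3,4-dimethyloxolan-3-yl acetate A1. No ring is closed.
- **In favour:** It uses the fact that both aryl groups are identical, so one reagent serves twice. The C3 acetate can bridge to the C2 cation and send the aryl group trans to the C3 oxygen, and attack anti to the C4 methyl gives the trans relation at C5; both outcomes are what the target needs. No resolution is needed for C2, and after A1 only ester cleavage and debenzylation remain.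
- **Against:** A2 is not purchasable, and its two stereocentres (the tertiary carbinol beside the methine) are the hard part of the target, so the key step postpones the central problem. The second ionisation would run on a 2-aryloxolane whose own benzylic C–O bond is labile to BF3·OEt2. A tertiary acetate may eliminate or be trapped as an orthoester. C5 would rest on 1,2-induction by one methyl group.
- **Comparison:** In convergence and in steps after the core it is better than the chosen plan, and its control of C2 by participation is at least the equal of the relay used here. On structure the chosen plan is stronger, because its key step creates C3 and C4. On mechanism, two successive cations on an electron-rich aryl oxolane are harder to hold than one cation closed intramolecularly. Overall step economy would be decided by the route to A2, which is expected to cost more steps than are saved.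

**Alternative 2:** The cut is C4–C5 inside the ring, with both ring C–O bonds already present in an acetal: (2R,4R,5Z)-2,4-bis[4-(benzyloxy)-3-methoxyphenyl]-5-ethylidene-1,3-dioxolane A5. A5 would come from (2R)-2-[4-(benzyloxy)-3-methoxyphenyl]-2-hydroxyacetic acid A6 and 8, followed by ethylidenation of the dioxolanone carbonyl.
- **Forward key step:** Me2AlCl would open A5 to an oxocarbenium ion and an aluminium enolate that reclose through carbon (Petasis–Ferrier rearrangement) to (2R,4S,5R)-2,5-bis[4-(benzyloxy)-3-methoxyphenyl]-4-methyloxolan-3-one A4.
- **In favour:** The 2,5-cis relation of the aryl groups is the intrinsic outcome of this rearrangement. The absolute configuration comes from A6. The C4 methyl is α to the ketone and can settle trans to the C5 aryl. A4 would be reached in about three steps.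
- **Against:** A4 lacks both C3 substituents. A methyl nucleophile must then add to the C3 ketone from the face that carries the neighbouring C2 aryl group, whereas sterics favour the face beside the C4 methyl, which leads to the C3 epimer. The ketone is flanked by an acidic, benzylic, α-oxygenated C2–H (enolisation, epimerisation). Ethylidenation of an ester-type carbonyl needs a titanium alkylidene reagent and raises an alkene-geometry question.
- **Comparison:** On step economy it is better than the chosen plan. On the 2,5-cis relation it is equal or better, since that relation is built in and does not depend on a cation closure. On mechanism, the reactivity of the key step is less in doubt than that of a cycloaddition to a hindered alkene. On structure the chosen plan is better where it matters most: it fixes the tertiary C3–O bond by a stereospecific cycloaddition and does not rely on a facial choice at a ketone.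

**Alternative 3:** The cut is C3–C4 together with both C–O1 bonds. The pieces are (E)-isoeugenol A8, (Z)-1-(4-hydroxy-3-methoxyphenyl)prop-1-en-2-yl acetate A9 and a molecule of water.
- **Forward key step:** Laccase and O2 would oxidise A8 and A9 to phenoxyl radicals, and a dirigent protein would pair them at the side-chain β-carbons (C3–C4). The bis(quinone methide) would take up water at one benzylic carbon, and the new hydroxyl would close onto the other, giving (2R,3S,4S,5R)-2,5-bis(4-hydroxy-3-methoxyphenyl)-3,4-dimethyloxolan-3-yl acetate A7. Ester cleavage would then give 18.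
- **In favour:** One operation from two simple phenols, no protecting groups, one C–C bond, two C–O bonds, the ring and all four stereocentres at once, along the lines of lignan biosynthesis.
- **Against:** A8 prefers to couple with itself and through its ring or phenol oxygen. Cross-coupling of two phenols of different oxidation potential is statistical at best. No dirigent protein is known that pairs this hetero-couple with the required sense, so without protein engineering a racemic mixture of diastereomers is to be expected. Water must compete with other nucleophiles. A9 is an enol ester open to hydrolysis.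
- **Comparison:** On step economy it is far better than the chosen plan, and on protecting-group economy as well. On structure it addresses the whole skeleton directly, which the chosen plan does not. On mechanism it rests four selectivities (chemo, regio, diastereo, enantio) on one hypothetical biocatalyst, whereas the chosen plan assigns each stereocentre to a defined element.

Key step: step 6

Remark: 8 is taken as a purchasable aldehyde; 15 and 16 are carried as mixtures of epimers at the former ketone carbon because that centre is re-set in step 10; the carbinol descriptor changes from S (6, 7) to R (12 onwards) only because the CIP ranking of its neighbours changes, not because a bond at that carbon is touched.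

## Route

Step 1
Reactants: 1 4-bromo-2-methoxyphenol
Product: 2 1-(benzyloxy)-4-bromo-2-methoxybenzene
Conditions: BnBr, K2CO3, DMF, rt
Reagents that add atoms: benzyl bromide, BrCc1ccccc1
Why: Williamson ether synthesis; the phenoxide displaces bromide from a primary benzylic halide, and the aryl bromide is inert under these conditions.

Step 2
Reactants: 2 1-(benzyloxy)-4-bromo-2-methoxybenzene; 3 tiglic aldehyde, (2E)-2-methylbut-2-enal
Product: 5 (2E)-1-[4-(benzyloxy)-3-methoxyphenyl]-2-methylbut-2-en-1-ol (racemic), via arylmagnesium bromide 4 (not isolated)
Conditions: Mg, I2 (cat.), THF, 50 °C; then 3, −20 °C → rt; aq. NH4Cl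
Reagents that add atoms: none
Why: Grignard formation and 1,2-addition to an α-branched enal, for which conjugate addition is not competitive; the E alkene of 3 is carried over unchanged and the carbinol centre is formed racemic. A buffered work-up is used because the product is a benzylic and allylic alcohol on an electron-rich ring.

Step 3
Reactants: 5 (2E)-1-[4-(benzyloxy)-3-methoxyphenyl]-2-methylbut-2-en-1-ol (racemic)
Product: 6 (1S,2E)-1-[4-(benzyloxy)-3-methoxyphenyl]-2-methylbut-2-en-1-ol
Conditions: Ti(OiPr)4 (15 mol%), L-(+)-DIPT (20 mol%), t-BuOOH (0.6 equiv), 4 Å MS, CH2Cl2, −20 °C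
Reagents that add atoms: none
Why: Sharpless kinetic resolution; with L-(+)-tartrate the (R)-enantiomer is epoxidised fast to the erythro epoxy alcohol and the (S)-enantiomer is left, to be recovered once slightly more than half of 5 has reacted. A secondary allylic alcohol with an E-trisubstituted alkene and no substituent cis to the carbinol belongs to the class with the largest rate difference. This step sets C2.

Step 4
Reactants: 6 (1S,2E)-1-[4-(benzyloxy)-3-methoxyphenyl]-2-methylbut-2-en-1-ol
Product: 7 tert-butyl{[(1S,2E)-1-[4-(benzyloxy)-3-methoxyphenyl]-2-methylbut-2-en-1-yl]oxy}dimethylsilane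
Conditions: TBSCl, imidazole, DMF, rt
Reagents that add atoms: tert-butyldimethylsilyl chloride, CC(C)(C)[Si](C)(C)Cl
Why: Standard silylation of a secondary alcohol under basic conditions that cannot ionise the benzylic allylic C–O bond; the ether removes the hydrogen-bond donor and supplies the group that sits inside in the key step.

Step 5
Reactants: 8 4-(benzyloxy)-3-methoxybenzaldehyde (O-benzylvanillin)
Product: 9 (E)-4-(benzyloxy)-3-methoxybenzaldehyde oxime
Conditions: NH2OH·HCl, NaOAc, EtOH/H2O, rt
Reagents that add atoms: hydroxylamine hydrochloride, NO.Cl
Why: Oxime condensation of an aromatic aldehyde, which gives the E isomer.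

Step 6
Reactants: 9 (E)-4-(benzyloxy)-3-methoxybenzaldehyde oxime; 7 tert-butyl{[(1S,2E)-1-[4-(benzyloxy)-3-methoxyphenyl]-2-methylbut-2-en-1-yl]oxy}dimethylsilane
Product: 12 (4S,5S)-3-[4-(benzyloxy)-3-methoxyphenyl]-5-{(R)-[4-(benzyloxy)-3-methoxyphenyl][(tert-butyldimethylsilyl)oxy]methyl}-4,5-dimethyl-4,5-dihydro-1,2-oxazole, via hydroximoyl chloride 10 (not isolated), via nitrile oxide 11 (not isolated)
Conditions: 9 (3 equiv), NCS, pyridine (cat.), CHCl3, 40 °C; then 7, Et3N (slow addition), 45 °C
Reagents that add atoms: none
Why: NCS chlorinates the oxime carbon to give 10, and Et3N then removes HCl to release the nitrile oxide 11, which adds to the alkene of 7 in a concerted, asynchronous, suprafacial Huisgen cycloaddition; the closest known class is the addition of nitrile oxides to chiral allylic ethers. The isoxazoline ring is closed by the cycloaddition itself, C4–C5 and C3–O forming in one five-centre transition state, so no separate cyclisation mode has to be met. The dipole oxygen goes to the fully substituted C3 and the aryl-bearing dipole carbon to the less hindered C4, as is usual for trisubstituted alkenes and for allylic ethers. C4 is fixed relative to C3 by stereospecific cis addition to the E alkene, so the two methyl groups are cis on the isoxazoline and become trans in the later oxolane. C3 and C4 are fixed relative to C2 by the conformation of the allylic centre: the C3 methyl forces the small hydrogen into the outside position (1,2-allylic strain), the silyloxy group takes the inside position and the aryl group stands anti, so the dipole arrives on the face opposite the aryl group. This arrangement gives the (4S,5S) adduct with the (R)-carbinol, which is the relative configuration of the target. The step needs regio-, face- and chemoselectivity (cycloaddition against dimerisation of 11 to a furoxan); the first two are secured by the substitution pattern and the allylic silyl ether, the third by keeping 11 at a low stationary concentration and in excess over 7, with all NCS consumed before 7 is added.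

Step 7
Reactants: 12 (4S,5S)-3-[4-(benzyloxy)-3-methoxyphenyl]-5-{(R)-[4-(benzyloxy)-3-methoxyphenyl][(tert-butyldimethylsilyl)oxy]methyl}-4,5-dimethyl-4,5-dihydro-1,2-oxazole
Product: 14 (2R,3S,4R)-1,4-bis[4-(benzyloxy)-3-methoxyphenyl]-4-[(tert-butyldimethylsilyl)oxy]-3-hydroxy-2,3-dimethylbutan-1-one, via hydroxy imine 13 (not isolated)
Conditions: Mo(CO)6, MeCN/H2O (15:1), 80 °C
Reagents that add atoms: water, O
Why: Reductive N–O cleavage of an isoxazoline by zerovalent molybdenum, followed by hydrolysis of the ketimine 13 in the wet solvent; the medium is close to neutral, so the stereocentre α to the new ketone and the tertiary aldol linkage should survive, and benzyl and silyl ethers are not touched. No stereocentre is formed; the descriptor of the α-carbon changes only through CIP ranking.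

Step 8
Reactants: 14 (2R,3S,4R)-1,4-bis[4-(benzyloxy)-3-methoxyphenyl]-4-[(tert-butyldimethylsilyl)oxy]-3-hydroxy-2,3-dimethylbutan-1-one
Product: 15 (2S,3S,4R)-1,4-bis[4-(benzyloxy)-3-methoxyphenyl]-4-[(tert-butyldimethylsilyl)oxy]-2,3-dimethylbutane-1,3-diol (both C1 epimers)
Conditions: NaBH4, MeOH/THF, 0 °C → rt
Reagents that add atoms: none
Why: Hydride reduction of an aryl ketone; the new carbinol centre is deliberately left uncontrolled because it is re-set in step 10. Removing the ketone before any fluoride is used closes the retro-aldol pathway.

Step 9
Reactants: 15 (2S,3S,4R)-1,4-bis[4-(benzyloxy)-3-methoxyphenyl]-4-[(tert-butyldimethylsilyl)oxy]-2,3-dimethylbutane-1,3-diol (both C1 epimers)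
Product: 16 (1R,2S,3S)-1,4-bis[4-(benzyloxy)-3-methoxyphenyl]-2,3-dimethylbutane-1,2,4-triol (both C4 epimers)
Conditions: Bu4NF, THF, rt → 45 °C
Reagents that add atoms: none
Why: Fluoride cleavage of the silyl ether; the substrate holds no carbonyl group and no base-labile centre, and benzyl ethers are inert.

Step 10
Reactants: 16 (1R,2S,3S)-1,4-bis[4-(benzyloxy)-3-methoxyphenyl]-2,3-dimethylbutane-1,2,4-triol (both C4 epimers)
Product: 17 (2R,3S,4S,5R)-2,5-bis[4-(benzyloxy)-3-methoxyphenyl]-3,4-dimethyloxolan-3-ol
Conditions: CSA (0.1 equiv), CH2Cl2, 0 °C → rt
Reagents that add atoms: none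
Why: Acid-catalysed SN1 cycloetherification (5-exo closure of the C2 hydroxyl onto the p-alkoxybenzylic cation at C5); both epimers of 16 converge on one planar cation, and closure places the C5 aryl trans to the C4 methyl, which is the kinetic and the thermodynamic preference in this lignan class. C2 is expected to stay intact because a cation there would stand beside the electron-withdrawing C3 oxygen; the four-membered alternative through the C3 hydroxyl is not competitive.

Step 11
Reactants: 17 (2R,3S,4S,5R)-2,5-bis[4-(benzyloxy)-3-methoxyphenyl]-3,4-dimethyloxolan-3-ol
Product: 18 (2R,3S,4S,5R)-2,5-bis(4-hydroxy-3-methoxyphenyl)-3,4-dimethyloxolan-3-ol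
Conditions: H2 (1 atm), 10% Pd/C, EtOAc, rt
Reagents that add atoms: none
Why: Hydrogenolysis of two aryl benzyl ethers in a neutral, non-acidic solvent; these primary benzyl–OAr bonds cleave much faster than the secondary benzylic C–O bonds of the ring, so the reaction is stopped after two equivalents of hydrogen.

## Compound list

1 | 4-bromo-2-methoxyphenol | COc1cc(Br)ccc1O | starting material
2 | 1-(benzyloxy)-4-bromo-2-methoxybenzene | COc1cc(Br)ccc1OCc1ccccc1 | intermediate
3 | tiglic aldehyde, (2E)-2-methylbut-2-enal | C/C=C(\C)C=O | starting material
4 | [4-(benzyloxy)-3-methoxyphenyl]magnesium bromide (not isolated) | COc1cc([Mg]Br)ccc1OCc1ccccc1 | intermediate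
5 | (2E)-1-[4-(benzyloxy)-3-methoxyphenyl]-2-methylbut-2-en-1-ol, racemic | COc1cc(C(O)/C(C)=C/C)ccc1OCc1ccccc1 | intermediate
6 | (1S,2E)-1-[4-(benzyloxy)-3-methoxyphenyl]-2-methylbut-2-en-1-ol | COc1cc([C@@H](O)/C(C)=C/C)ccc1OCc1ccccc1 | intermediate
7 | tert-butyl{[(1S,2E)-1-[4-(benzyloxy)-3-methoxyphenyl]-2-methylbut-2-en-1-yl]oxy}dimethylsilane | COc1cc([C@@H](O[Si](C)(C)C(C)(C)C)/C(C)=C/C)ccc1OCc1ccccc1 | intermediate
8 | 4-(benzyloxy)-3-methoxybenzaldehyde (O-benzylvanillin) | COc1cc(C=O)ccc1OCc1ccccc1 | starting material
9 | (E)-4-(benzyloxy)-3-methoxybenzaldehyde oxime | COc1cc(/C=N/O)ccc1OCc1ccccc1 | intermediate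
10 | (Z)-4-(benzyloxy)-N-hydroxy-3-methoxybenzenecarboximidoyl chloride (not isolated) | COc1cc(/C(Cl)=N/O)ccc1OCc1ccccc1 | intermediate
11 | 4-(benzyloxy)-3-methoxybenzonitrile oxide (not isolated) | COc1cc(C#[N+][O-])ccc1OCc1ccccc1 | intermediate
12 | (4S,5S)-3-[4-(benzyloxy)-3-methoxyphenyl]-5-{(R)-[4-(benzyloxy)-3-methoxyphenyl][(tert-butyldimethylsilyl)oxy]methyl}-4,5-dimethyl-4,5-dihydro-1,2-oxazole | COc1cc([C@@H](O[Si](C)(C)C(C)(C)C)[C@@]2(C)ON=C(c3ccc(OCc4ccccc4)c(OC)c3)[C@@H]2C)ccc1OCc1ccccc1 | intermediate
13 | (1R,2S,3S)-1,4-bis[4-(benzyloxy)-3-methoxyphenyl]-1-[(tert-butyldimethylsilyl)oxy]-4-imino-2,3-dimethylbutan-2-ol (not isolated) | COc1cc([C@@H](O[Si](C)(C)C(C)(C)C)[C@@](C)(O)[C@@H](C)C(=N)c2ccc(OCc3ccccc3)c(OC)c2)ccc1OCc1ccccc1 | intermediate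
14 | (2R,3S,4R)-1,4-bis[4-(benzyloxy)-3-methoxyphenyl]-4-[(tert-butyldimethylsilyl)oxy]-3-hydroxy-2,3-dimethylbutan-1-one | COc1cc([C@@H](O[Si](C)(C)C(C)(C)C)[C@@](C)(O)[C@@H](C)C(=O)c2ccc(OCc3ccccc3)c(OC)c2)ccc1OCc1ccccc1 | intermediate
15 | (2S,3S,4R)-1,4-bis[4-(benzyloxy)-3-methoxyphenyl]-4-[(tert-butyldimethylsilyl)oxy]-2,3-dimethylbutane-1,3-diol, both C1 epimers | COc1cc([C@@H](O[Si](C)(C)C(C)(C)C)[C@@](C)(O)[C@@H](C)C(O)c2ccc(OCc3ccccc3)c(OC)c2)ccc1OCc1ccccc1 | intermediate
16 | (1R,2S,3S)-1,4-bis[4-(benzyloxy)-3-methoxyphenyl]-2,3-dimethylbutane-1,2,4-triol, both C4 epimers | COc1cc([C@@H](O)[C@@](C)(O)[C@@H](C)C(O)c2ccc(OCc3ccccc3)c(OC)c2)ccc1OCc1ccccc1 | intermediate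
17 | (2R,3S,4S,5R)-2,5-bis[4-(benzyloxy)-3-methoxyphenyl]-3,4-dimethyloxolan-3-ol | COc1cc([C@H]2O[C@@H](c3ccc(OCc4ccccc4)c(OC)c3)[C@H](C)[C@]2(C)O)ccc1OCc1ccccc1 | intermediate
18 | (2R,3S,4S,5R)-2,5-bis(4-hydroxy-3-methoxyphenyl)-3,4-dimethyloxolan-3-ol | COc1cc([C@H]2O[C@@H](c3ccc(O)c(OC)c3)[C@H](C)[C@]2(C)O)ccc1O | target

## Step count and least certain steps

Total: 11 steps. Longest linear sequence: 10 steps (steps 1–4, then 6–11); the second branch (step 5) joins at step 6.

**Step 6 (key step).**
- **Risk:** The trisubstituted alkene of 7, flanked by a bulky silyloxy-bearing carbon, may react so slowly that 11 is lost by dimerisation to a furoxan. The facial preference may also be only moderate, because it rests on a conformational bias and not on a covalent constraint.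
- **Fallback (sets out from 3, 10 and 4; returns at 12):** C3 and C4 are set first on a small hydroxyl-directed dipolarophile, and the C2 carbinol is built afterwards.
  - 3 is reduced (NaBH4, CeCl3·7H2O, MeOH, 0 °C) to (2E)-2-methylbut-2-en-1-ol F1.
  - The zinc alkoxide of F1, made with Et2Zn in the presence of diisopropyl tartrate, takes up 11 released from 10 in the same flask. This is a tartrate-controlled, alkoxide-directed nitrile oxide cycloaddition, which is faster and regiodirecting; the tartrate enantiomer is chosen to lead into the (4S,5S) series. The product is [(4S,5S)-3-[4-(benzyloxy)-3-methoxyphenyl]-4,5-dimethyl-4,5-dihydro-1,2-oxazol-5-yl]methanol F2.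
  - Dess–Martin oxidation gives the non-enolisable (4S,5S)-3-[4-(benzyloxy)-3-methoxyphenyl]-4,5-dimethyl-4,5-dihydro-1,2-oxazole-5-carbaldehyde F3.
  - Addition of 4 in THF at −78 °C under Felkin–Anh (non-chelation) control, with the ring oxygen anti to the incoming aryl group and the nucleophile passing the methyl group, gives (R)-[4-(benzyloxy)-3-methoxyphenyl][(4S,5S)-3-[4-(benzyloxy)-3-methoxyphenyl]-4,5-dimethyl-4,5-dihydro-1,2-oxazol-5-yl]methanol F4.
  - Silylation as in step 4 gives 12.

**Step 3.**
- **Risk:** Erosion of enantiomeric purity, either because the rate difference is smaller for an aryl carbinol than for an alkyl carbinol, or because tetravalent titanium ionises the electron-rich benzylic allylic alcohol (racemisation, allylic transposition).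
- **Fallback (sets out from 5; returns at 6):** The whole of 5 is oxidised with MnO2 in CH2Cl2 to (2E)-1-[4-(benzyloxy)-3-methoxyphenyl]-2-methylbut-2-en-1-one F5. F5 is reduced with BH3·SMe2 and the (R)-B-methyl oxazaborolidine (CBS reduction) to 6. This takes the coplanar aryl group as the larger flank; the uncertain discrimination between two sp2 flanks is the reason this sequence is the fallback and not the first choice.

**Step 10.**
- **Risk:** Ionisation at C2 as well as at C5 (pinacol-type shift from C3 or loss of the C2 configuration), and loss of a proton from the C5 cation to a styrene with scrambling of C4.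
- **Fallback (sets out from 15; returns at 17):** Step 9 is left out, and 15 is treated with BF3·OEt2 in CH2Cl2 at −78 → −20 °C. Only the free C5 hydroxyl can then ionise; the silyl ether oxygen at C2 acts as the nucleophile and loses its silyl group after ring closure (desilylative cycloetherification), so C2 is capped throughout. This fallback passes through no new compound (F0).

**Step 11.**
- **Risk:** Over-reduction, that is hydrogenolysis of one of the benzylic C–O bonds of the ring with ring opening.
- **Fallback (sets out from 16; returns at 18):** The order of the last two steps is exchanged. 16 is debenzylated (H2, Pd/C, EtOAc) while no benzylic ring ether exists yet, giving (1R,2S,3S)-1,4-bis(4-hydroxy-3-methoxyphenyl)-2,3-dimethylbutane-1,2,4-triol F6. The ring is then closed under very mild acid (PPTS, CH2Cl2/MeCN) through the p-quinone methide at C5, in the manner of the biosynthetic closure, to give 18 directly.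

## Further compounds

F1 | step 6 | (2E)-2-methylbut-2-en-1-ol | C/C=C(\C)CO
F2 | step 6 | [(4S,5S)-3-[4-(benzyloxy)-3-methoxyphenyl]-4,5-dimethyl-4,5-dihydro-1,2-oxazol-5-yl]methanol | OC[C@@]1(C)ON=C(c2ccc(OCc3ccccc3)c(OC)c2)[C@@H]1C
F3 | step 6 | (4S,5S)-3-[4-(benzyloxy)-3-methoxyphenyl]-4,5-dimethyl-4,5-dihydro-1,2-oxazole-5-carbaldehyde | O=C[C@@]1(C)ON=C(c2ccc(OCc3ccccc3)c(OC)c2)[C@@H]1C
F4 | step 6 | (R)-[4-(benzyloxy)-3-methoxyphenyl][(4S,5S)-3-[4-(benzyloxy)-3-methoxyphenyl]-4,5-dimethyl-4,5-dihydro-1,2-oxazol-5-yl]methanol | COc1cc([C@@H](O)[C@@]2(C)ON=C(c3ccc(OCc4ccccc4)c(OC)c3)[C@@H]2C)ccc1OCc1ccccc1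
F5 | step 3 | (2E)-1-[4-(benzyloxy)-3-methoxyphenyl]-2-methylbut-2-en-1-one | COc1cc(C(=O)/C(C)=C/C)ccc1OCc1ccccc1
F0 | step 10 | none | none
F6 | step 11 | (1R,2S,3S)-1,4-bis(4-hydroxy-3-methoxyphenyl)-2,3-dimethylbutane-1,2,4-triol, both C4 epimers | COc1cc([C@@H](O)[C@@](C)(O)[C@@H](C)C(O)c2ccc(O)c(OC)c2)ccc1O
A1 | alternative 1 | (2R,3S,4S,5R)-2,5-bis[4-(benzyloxy)-3-methoxyphenyl]-3,4-dimethyloxolan-3-yl acetate | COc1cc([C@H]2O[C@@H](c3ccc(OCc4ccccc4)c(OC)c3)[C@H](C)[C@]2(C)OC(C)=O)ccc1OCc1ccccc1
A2 | alternative 1 | (3S,4R)-3-(acetyloxy)-3,4-dimethyloxolane-2,5-diyl diacetate, anomeric mixture | CC(=O)OC1OC(OC(C)=O)[C@H](C)[C@]1(C)OC(C)=O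
A3 | alternative 1 | [4-(benzyloxy)-3-methoxyphenyl]zinc bromide | COc1cc([Zn]Br)ccc1OCc1ccccc1
A4 | alternative 2 | (2R,4S,5R)-2,5-bis[4-(benzyloxy)-3-methoxyphenyl]-4-methyloxolan-3-one | COc1cc([C@H]2O[C@@H](c3ccc(OCc4ccccc4)c(OC)c3)[C@H](C)C2=O)ccc1OCc1ccccc1
A5 | alternative 2 | (2R,4R,5Z)-2,4-bis[4-(benzyloxy)-3-methoxyphenyl]-5-ethylidene-1,3-dioxolane | C/C=C1\O[C@H](c2ccc(OCc3ccccc3)c(OC)c2)O[C@@H]1c1ccc(OCc2ccccc2)c(OC)c1
A6 | alternative 2 | (2R)-2-[4-(benzyloxy)-3-methoxyphenyl]-2-hydroxyacetic acid | COc1cc([C@@H](O)C(=O)O)ccc1OCc1ccccc1
A7 | alternative 3 | (2R,3S,4S,5R)-2,5-bis(4-hydroxy-3-methoxyphenyl)-3,4-dimethyloxolan-3-yl acetate | COc1cc([C@H]2O[C@@H](c3ccc(O)c(OC)c3)[C@H](C)[C@]2(C)OC(C)=O)ccc1O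
A8 | alternative 3 | (E)-isoeugenol, 2-methoxy-4-[(1E)-prop-1-en-1-yl]phenol | COc1cc(/C=C/C)ccc1O
A9 | alternative 3 | (Z)-1-(4-hydroxy-3-methoxyphenyl)prop-1-en-2-yl acetate | COc1cc(/C=C(/C)OC(C)=O)ccc1O
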